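1. Retrosynthesis: the four O–CH3 bonds are cut last. In each cyclopentane ring (C1 = benzylic quaternary carbon, C2 = CMe2, C3 and C4 = the next two CH2, C5 = the CH2 on C1) the C3 methylene is traced back to a ketone and the C1 methyl to a formyl group (Wolff–Kishner), and the formyl group to a vinyl group (ozonolysis).
2. Key cut: C3–C4 of both rings, by enantioselective hydroacylation with [Rh(nbd)2]BF4/BINAP of an achiral bis(3-aryl-3-ethenyl-2,2-dimethylpent-4-enal). The enabling feature is that C3 sits next to the CMe2 carbon and can be a non-enolisable aldehyde carbon, while C4–C5 and the C1 methyl can both be vinyl groups, so C1 becomes a prochiral carbon with two enantiotopic vinyl groups.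
3. Further cuts: C1–C2 (Claisen rearrangement of the 2-methylprop-1-enyl ether of a 3-arylpenta-2,4-dien-1-ol), the dienol side chain (Sonogashira, hydroalumination–iodination, Suzuki), and the central CH2–CH2 bond (McMurry coupling of 3-bromo-4,5-dimethoxybenzaldehyde, then hydrogenation).
4. Forward: the bibenzyl core is made first and both side chains are grown together, each reagent being used twice per molecule; the two cyclopentanone rings are closed in one twofold step, then trimmed to trimethylcyclopentyl groups and deprotected.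
5. Stereochemistry: both (S) centres arise in the key step by ligand control (choice between enantiotopic vinyl groups); they are quaternary and cannot epimerise; the twofold reaction enriches the (S,S) isomer at the cost of a minor meso isomer, removed at the diketone stage.

Key step: step 7

Assumption: BINAP is used as the enantiomer whose complex favours the vinyl group that leads to the (S) centre; 1-iodo-2-methylprop-1-ene and (S)-but-3-yn-2-ol are taken as catalogue compounds.

Step 1
Reactants: 1 3-bromo-4,5-dimethoxybenzaldehyde (two molecules)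
Product: 2 (E)-1,2-bis(3-bromo-4,5-dimethoxyphenyl)ethene
Conditions: TiCl4, Zn, THF, 0 °C → reflux
Reagents that add atoms: none
Why: McMurry reductive homocoupling of an aromatic aldehyde by low-valent titanium (pinacolate formation, then deoxygenation) is reliable for electron-rich benzaldehydes and should leave the aryl bromide untouched; the alkene geometry is irrelevant.

Step 2
Reactants: 2 (E)-1,2-bis(3-bromo-4,5-dimethoxyphenyl)ethene
Product: 3 1,2-bis(3-bromo-4,5-dimethoxyphenyl)ethane
Conditions: H2 (1 atm), PtO2 (cat.), EtOAc/THF, rt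
Reagents that add atoms: none
Why: Heterogeneous catalytic hydrogenation of the stilbene C=C over platinum is fast at room temperature and, unlike palladium, is not expected to hydrogenolyse the aryl C–Br bonds.

Step 3
Reactants: 3 1,2-bis(3-bromo-4,5-dimethoxyphenyl)ethane; 4 prop-2-yn-1-ol (two molecules)
Product: 5 1,2-bis[3-(3-hydroxyprop-1-yn-1-yl)-4,5-dimethoxyphenyl]ethane
Conditions: PdCl2(MeCN)2 (cat.), XPhos (cat.), Cs2CO3, prop-2-yn-1-ol (excess), MeCN, 80 °C
Reagents that add atoms: none
Why: Twofold copper-free Sonogashira coupling, one alkyne per aryl bromide; the bulky biarylphosphine should allow oxidative addition of zerovalent palladium to the electron-rich, ortho-methoxy aryl bromide, and the free hydroxyl group is tolerated.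

Step 4
Reactants: 5 1,2-bis[3-(3-hydroxyprop-1-yn-1-yl)-4,5-dimethoxyphenyl]ethane
Product: 7 1,2-bis{3-[(1Z)-3-hydroxy-1-iodoprop-1-en-1-yl]-4,5-dimethoxyphenyl}ethane, via disodium bis(oxa-aluminacycle) 6 (not isolated)
Conditions: NaAlH2(OCH2CH2OMe)2 (excess), THF, 0 °C → rt; then I2 (excess), THF, −78 → 0 °C
Reagents that add atoms: iodine, II
Why: Alkoxide-directed trans-hydroalumination of a propargylic alcohol delivers hydride to C2 and aluminium to the aryl-bearing C3 within a five-membered oxa-aluminacycle, and iodinolysis of each C–Al bond with retention (one I2 per alkenyl–aluminium bond) should give the (Z)-3-iodoallylic alcohol.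

Step 5
Reactants: 7 1,2-bis{3-[(1Z)-3-hydroxy-1-iodoprop-1-en-1-yl]-4,5-dimethoxyphenyl}ethane; 8 2-ethenyl-4,4,5,5-tetramethyl-1,3,2-dioxaborolane (two molecules)
Product: 9 1,2-bis{3-[(3E)-5-hydroxypenta-1,3-dien-3-yl]-4,5-dimethoxyphenyl}ethane
Conditions: Pd(dppf)Cl2 (cat.), K2CO3, 1,4-dioxane/H2O, 60 °C
Reagents that add atoms: none
Why: Twofold Suzuki–Miyaura coupling of an alkenyl iodide with a vinylboronate proceeds with retention of alkene geometry and tolerates the free allylic alcohol; the dienol should be used promptly.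

Step 6
Reactants: 9 1,2-bis{3-[(3E)-5-hydroxypenta-1,3-dien-3-yl]-4,5-dimethoxyphenyl}ethane; 10 1-iodo-2-methylprop-1-ene (two molecules)
Product: 12 3,3'-[ethane-1,2-diylbis(2,3-dimethoxybenzene-5,1-diyl)]bis(3-ethenyl-2,2-dimethylpent-4-enal), via bis(allyl 2-methylprop-1-enyl ether) 11 (not isolated)
Conditions: CuI (cat.), 3,4,7,8-tetramethyl-1,10-phenanthroline (cat.), Cs2CO3, 1-iodo-2-methylprop-1-ene (excess), o-xylene, 120 → 140 °C, sealed tube
Reagents that add atoms: none
Why: Copper-catalysed C–O coupling of each allylic alcohol with one molecule of the vinyl iodide under basic, non-ionising conditions gives the allyl vinyl ether, which should undergo Claisen [3,3] rearrangement in the same flask (chair transition state, driven by C=O formation) to join the two quaternary carbons; the former alkene carbon becomes a prochiral centre with two vinyl groups, so the geometry of 9 does not matter.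

Step 7
Reactants: 12 3,3'-[ethane-1,2-diylbis(2,3-dimethoxybenzene-5,1-diyl)]bis(3-ethenyl-2,2-dimethylpent-4-enal)
Product: 13 (3S,3'S)-3,3'-[ethane-1,2-diylbis(2,3-dimethoxybenzene-5,1-diyl)]bis(3-ethenyl-2,2-dimethylcyclopentan-1-one)
Conditions: [Rh(nbd)2]BF4 (cat.), BINAP (cat., enantiomer giving the (S,S) diketone), H2 (activation, then purged), CH2Cl2, rt → 40 °C
Reagents that add atoms: none
Why: Oxidative addition of each aldehyde C–H bond to the cationic monovalent rhodium–BINAP fragment gives an acyl hydride of trivalent rhodium; one of the two vinyl groups on C1 coordinates and inserts with hydride going to the internal carbon (C5), and C–C reductive elimination from the six-membered acyl(alkyl)rhodacycle forms the C3–C4 bond and releases the catalyst. The closest known reaction type is the enantioselective intramolecular hydroacylation of 4-pentenals with cationic rhodium bisphosphine complexes such as [Rh(BINAP)]ClO4, including its use to desymmetrise 3,3-dialkenyl-4-pentenals with formation of a quaternary stereocentre. Each cyclopentanone ring is closed in a formal 5-endo-trig mode (both alkene carbons end up in the ring), feasible because the bond forms by reductive elimination from the metallacycle and not by direct attack on the alkene. The new stereocentre C1 of each ring is controlled by the chiral ligand alone, which decides which enantiotopic vinyl group is bound and inserted; the (S,S) isomer should dominate, and the twofold reaction turns most mismatched events into the meso diastereomer, which is to be removed here by crystallisation or preparative HPLC. The step needs enantiotopic-group selectivity, anti-Markovnikov insertion (cyclopentanone, not 2-methylcyclobutanone) and cyclisation faster than decarbonylation; the substrate helps with the last two, since quaternary C2 prevents enolisation and favours ring closure (gem-dialkyl effect) and the vinyl groups on quaternary C1 have no allylic hydrogen and cannot isomerise.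

Step 8
Reactants: 13 (3S,3'S)-3,3'-[ethane-1,2-diylbis(2,3-dimethoxybenzene-5,1-diyl)]bis(3-ethenyl-2,2-dimethylcyclopentan-1-one)
Product: 15 (1S,1'S)-1,1'-[ethane-1,2-diylbis(2,3-dimethoxybenzene-5,1-diyl)]bis(2,2-dimethyl-3-oxocyclopentane-1-carbaldehyde), via bis(1,2,4-trioxolane) 14 (not isolated)
Conditions: O3, CH2Cl2, −78 °C (stopped at the first excess of O3); then PPh3, −78 °C → rt
Reagents that add atoms: ozone, [O-][O+]=O
Why: Ozonolysis with reductive work-up (one ozone per vinyl group); at −78 °C ozone should cleave the remaining monosubstituted vinyl groups much faster than it attacks the dimethoxyarene, giving the non-enolisable aldehyde without touching the ketone or the quaternary stereocentre.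

Step 9
Reactants: 15 (1S,1'S)-1,1'-[ethane-1,2-diylbis(2,3-dimethoxybenzene-5,1-diyl)]bis(2,2-dimethyl-3-oxocyclopentane-1-carbaldehyde)
Product: 17 1,2-bis{3,4-dimethoxy-5-[(1S)-1,2,2-trimethylcyclopentyl]phenyl}ethane, via tetrakis-hydrazone 16 (not isolated)
Conditions: N2H4·H2O (excess), diethylene glycol, 130 °C; then KOH, 200 °C
Reagents that add atoms: none
Why: Wolff–Kishner reduction (Huang-Minlon procedure) turns each ring C=O into CH2 and each CHO into CH3 in one operation; the hydrazones are formed before base is added so that the non-enolisable α-aryl aldehyde is not deformylated, a cyclic azine between the two carbonyl groups of one ring would need a bridgehead C=N bond and should not form, and the quaternary stereocentres cannot epimerise.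

Step 10
Reactants: 17 1,2-bis{3,4-dimethoxy-5-[(1S)-1,2,2-trimethylcyclopentyl]phenyl}ethane
Product: 19 5,5'-(ethane-1,2-diyl)bis{3-[(1S)-1,2,2-trimethylcyclopentyl]benzene-1,2-diol}, via bis(bromobenzodioxaborole) 18 (not isolated)
Conditions: BBr3 (excess), CH2Cl2, −78 °C → rt; then H2O, under argon
Reagents that add atoms: none
Why: Lewis-acid cleavage of aryl methyl ethers by BBr3 should give the cyclic catechol bromoboronates, which are hydrolysed on work-up to the free catechols without affecting the hydrocarbon stereocentres.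

Compound list
1 | 3-bromo-4,5-dimethoxybenzaldehyde | O=Cc1cc(Br)c(OC)c(OC)c1 | starting material
2 | (E)-1,2-bis(3-bromo-4,5-dimethoxyphenyl)ethene | COc1cc(/C=C/c2cc(OC)c(OC)c(Br)c2)cc(Br)c1OC | intermediate
3 | 1,2-bis(3-bromo-4,5-dimethoxyphenyl)ethane | COc1cc(CCc2cc(OC)c(OC)c(Br)c2)cc(Br)c1OC | intermediate
4 | prop-2-yn-1-ol | C#CCO | starting material
5 | 1,2-bis[3-(3-hydroxyprop-1-yn-1-yl)-4,5-dimethoxyphenyl]ethane | COc1cc(CCc2cc(OC)c(OC)c(C#CCO)c2)cc(C#CCO)c1OC | intermediate
6 | disodium bis(oxa-aluminacycle): each alkynol unit of 5 as a 3-aryl-2,2-bis(2-methoxyethoxy)-2,5-dihydro-1,2-oxaaluminol-2-uide ring | [Na+].[Na+].COc1cc(CCc2cc(OC)c(OC)c(C3=CCO[Al-]3(OCCOC)OCCOC)c2)cc(C2=CCO[Al-]2(OCCOC)OCCOC)c1OC | intermediate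
7 | 1,2-bis{3-[(1Z)-3-hydroxy-1-iodoprop-1-en-1-yl]-4,5-dimethoxyphenyl}ethane | COc1cc(CCc2cc(OC)c(OC)c(/C(I)=C/CO)c2)cc(/C(I)=C/CO)c1OC | intermediate
8 | 2-ethenyl-4,4,5,5-tetramethyl-1,3,2-dioxaborolane | C=CB1OC(C)(C)C(C)(C)O1 | starting material
9 | 1,2-bis{3-[(3E)-5-hydroxypenta-1,3-dien-3-yl]-4,5-dimethoxyphenyl}ethane | COc1cc(CCc2cc(OC)c(OC)c(/C(C=C)=C/CO)c2)cc(/C(C=C)=C/CO)c1OC | intermediate
10 | 1-iodo-2-methylprop-1-ene | CC(C)=CI | starting material
11 | 1,2-bis{3,4-dimethoxy-5-[(3E)-5-(2-methylprop-1-en-1-yloxy)penta-1,3-dien-3-yl]phenyl}ethane | COc1cc(CCc2cc(OC)c(OC)c(/C(C=C)=C/COC=C(C)C)c2)cc(/C(C=C)=C/COC=C(C)C)c1OC | intermediate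
12 | 3,3'-[ethane-1,2-diylbis(2,3-dimethoxybenzene-5,1-diyl)]bis(3-ethenyl-2,2-dimethylpent-4-enal), achiral | COc1cc(CCc2cc(OC)c(OC)c(C(C=C)(C=C)C(C)(C)C=O)c2)cc(C(C=C)(C=C)C(C)(C)C=O)c1OC | intermediate
13 | (3S,3'S)-3,3'-[ethane-1,2-diylbis(2,3-dimethoxybenzene-5,1-diyl)]bis(3-ethenyl-2,2-dimethylcyclopentan-1-one) | COc1cc(CCc2cc(OC)c(OC)c([C@@]3(C=C)CCC(=O)C3(C)C)c2)cc([C@@]2(C=C)CCC(=O)C2(C)C)c1OC | intermediate
14 | bis(1,2,4-trioxolane): secondary ozonide at each former vinyl group of 13 | COc1cc(CCc2cc(OC)c(OC)c([C@@]3(C4OCOO4)CCC(=O)C3(C)C)c2)cc([C@@]2(C3OCOO3)CCC(=O)C2(C)C)c1OC | intermediate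
15 | (1S,1'S)-1,1'-[ethane-1,2-diylbis(2,3-dimethoxybenzene-5,1-diyl)]bis(2,2-dimethyl-3-oxocyclopentane-1-carbaldehyde) | COc1cc(CCc2cc(OC)c(OC)c([C@@]3(C=O)CCC(=O)C3(C)C)c2)cc([C@@]2(C=O)CCC(=O)C2(C)C)c1OC | intermediate
16 | tetrakis-hydrazone of 15 (hydrazone at each ketone and each aldehyde) | COc1cc(CCc2cc(OC)c(OC)c([C@@]3(C=NN)CCC(=NN)C3(C)C)c2)cc([C@@]2(C=NN)CCC(=NN)C2(C)C)c1OC | intermediate
17 | 1,2-bis{3,4-dimethoxy-5-[(1S)-1,2,2-trimethylcyclopentyl]phenyl}ethane | COc1cc(CCc2cc(OC)c(OC)c([C@@]3(C)CCCC3(C)C)c2)cc([C@@]2(C)CCCC2(C)C)c1OC | intermediate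
18 | bis(2-bromo-1,3,2-benzodioxaborole): each catechol of the target as its cyclic bromoboronate | BrB1Oc2cc(CCc3cc4OB(Br)Oc4c([C@@]5(C)CCCC5(C)C)c3)cc([C@@]3(C)CCCC3(C)C)c2O1 | intermediate
19 | 5,5'-(ethane-1,2-diyl)bis{3-[(1S)-1,2,2-trimethylcyclopentyl]benzene-1,2-diol} | CC1(C)CCC[C@]1(C)c1cc(CCc2cc(O)c(O)c([C@@]3(C)CCCC3(C)C)c2)cc(O)c1O | target

Step count
Total steps: 10. Longest linear sequence: 10 steps (from 1).

Steps most likely to fail

Step 7. The catalyst may discriminate poorly between the two enantiotopic vinyl groups, or decarbonylation of the hindered acyl rhodium hydride may outpace cyclisation. The fallback replaces catalyst control by 1,3-chirality transfer; it sets out from 3 and comes back at 15. Compound 3 is coupled with two molecules of (S)-but-3-yn-2-ol under the Sonogashira conditions of step 3 to give 1,2-bis{3-[(3S)-3-hydroxybut-1-yn-1-yl]-4,5-dimethoxyphenyl}ethane F1. NaAlH2(OCH2CH2OMe)2 converts it in the flask into the disodium bis(oxa-aluminacycle) F2, and I2 then gives the bis[(1Z,3S)-3-hydroxy-1-iodobut-1-enyl] compound F3. Suzuki coupling with two molecules of 8 gives the bis[(2S,3E)-2-hydroxyhexa-3,5-dien-4-yl] compound F4. Copper-catalysed coupling with two molecules of 10 as in step 6 gives the bis(allyl 2-methylprop-1-enyl ether) F5, which should rearrange through a chair in which the carbinol methyl is pseudo-equatorial (allylic strain with the cis vinyl group) to the bis[(3S,4E)-3-ethenyl-2,2-dimethylhex-4-enal] F6. In F6 each quaternary carbon carries one vinyl and one (E)-prop-1-enyl group, and its configuration is already fixed. An achiral catalyst such as [Rh(dppe)(acetone)2]BF4 should then close the ring on the terminal vinyl group only, giving the bis{(3S)-2,2-dimethyl-3-[(1E)-prop-1-enyl]cyclopentanone} F7. Ozonolysis via the bis(3-methyl-1,2,4-trioxolane) F8 and PPh3 work-up cleaves the propenyl groups and gives 15.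

Step 6. Bond formation between two quaternary carbons may be slow, so that a thermal [1,5]-hydrogen shift of the cis-dienyl ether or polymerisation of the diene competes at the temperature needed. The fallback runs the rearrangement at or below room temperature at the ester oxidation level; it sets out from 9 and comes back at 12. Compound 9 is acylated with two molecules of 2-methylpropanoyl chloride (Et3N, DMAP) to the bis(2-methylpropanoate) F9. LiN(i-Pr)2 and Me3SiCl in THF at −78 °C give the bis(trimethylsilyl ketene acetal) F10, which should undergo Ireland–Claisen rearrangement on warming to the bis(trimethylsilyl ester) F11, hydrolysed on work-up to the bis(3-ethenyl-2,2-dimethylpent-4-enoic acid) F12. LiAlH4 reduces it to the bis(3-ethenyl-2,2-dimethylpent-4-en-1-ol) F13, and Dess–Martin periodinane oxidation returns 12.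

Step 9. Hydrazone formation at the hindered ring ketones may be incomplete, the formyl groups may be lost under hot base before reduction, and some ether cleavage may occur (harmless, since step 10 removes all methyl groups). The fallback removes the four carbonyl oxygens by desulfurisation; it sets out from 15 and comes back at 17. Compound 15 is treated with ethane-1,2-dithiol and BF3·OEt2 to give the tetrakis(1,3-dithiolane) F14, and Raney nickel in refluxing EtOH reduces all four thioacetal carbons to CH2 or CH3, giving 17.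

Further compounds
F1 | step 7 | 1,2-bis{3-[(3S)-3-hydroxybut-1-yn-1-yl]-4,5-dimethoxyphenyl}ethane | COc1cc(CCc2cc(OC)c(OC)c(C#C[C@H](C)O)c2)cc(C#C[C@H](C)O)c1OC
F2 | step 7 | disodium bis(oxa-aluminacycle) from F1, each ring a (5S)-3-aryl-5-methyl-2,2-bis(2-methoxyethoxy)-2,5-dihydro-1,2-oxaaluminol-2-uide | [Na+].[Na+].COc1cc(CCc2cc(OC)c(OC)c(C3=C[C@H](C)O[Al-]3(OCCOC)OCCOC)c2)cc(C2=C[C@H](C)O[Al-]2(OCCOC)OCCOC)c1OC
F3 | step 7 | 1,2-bis{3-[(1Z,3S)-3-hydroxy-1-iodobut-1-en-1-yl]-4,5-dimethoxyphenyl}ethane | COc1cc(CCc2cc(OC)c(OC)c(/C(I)=C/[C@H](C)O)c2)cc(/C(I)=C/[C@H](C)O)c1OC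
F4 | step 7 | 1,2-bis{3-[(2S,3E)-2-hydroxyhexa-3,5-dien-4-yl]-4,5-dimethoxyphenyl}ethane | COc1cc(CCc2cc(OC)c(OC)c(/C(C=C)=C/[C@H](C)O)c2)cc(/C(C=C)=C/[C@H](C)O)c1OC
F5 | step 7 | bis(2-methylprop-1-enyl ether) of F4 | COc1cc(CCc2cc(OC)c(OC)c(/C(C=C)=C/[C@H](C)OC=C(C)C)c2)cc(/C(C=C)=C/[C@H](C)OC=C(C)C)c1OC
F6 | step 7 | (3S,3'S,4E,4'E)-3,3'-[ethane-1,2-diylbis(2,3-dimethoxybenzene-5,1-diyl)]bis(3-ethenyl-2,2-dimethylhex-4-enal) | COc1cc(CCc2cc(OC)c(OC)c([C@](C=C)(/C=C/C)C(C)(C)C=O)c2)cc([C@](C=C)(/C=C/C)C(C)(C)C=O)c1OC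
F7 | step 7 | (3S,3'S)-3,3'-[ethane-1,2-diylbis(2,3-dimethoxybenzene-5,1-diyl)]bis{2,2-dimethyl-3-[(1E)-prop-1-en-1-yl]cyclopentan-1-one} | COc1cc(CCc2cc(OC)c(OC)c([C@@]3(/C=C/C)CCC(=O)C3(C)C)c2)cc([C@@]2(/C=C/C)CCC(=O)C2(C)C)c1OC
F8 | step 7 | bis(3-methyl-1,2,4-trioxolane): secondary ozonide at each propenyl group of F7 | COc1cc(CCc2cc(OC)c(OC)c([C@@]3(C4OC(C)OO4)CCC(=O)C3(C)C)c2)cc([C@@]2(C3OC(C)OO3)CCC(=O)C2(C)C)c1OC
F9 | step 6 | bis(2-methylpropanoate) of 9 | COc1cc(CCc2cc(OC)c(OC)c(/C(C=C)=C/COC(=O)C(C)C)c2)cc(/C(C=C)=C/COC(=O)C(C)C)c1OC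
F10 | step 6 | bis(trimethylsilyl ketene acetal) of F9 | COc1cc(CCc2cc(OC)c(OC)c(/C(C=C)=C/COC(O[Si](C)(C)C)=C(C)C)c2)cc(/C(C=C)=C/COC(O[Si](C)(C)C)=C(C)C)c1OC
F11 | step 6 | bis(trimethylsilyl 3-ethenyl-2,2-dimethylpent-4-enoate) | COc1cc(CCc2cc(OC)c(OC)c(C(C=C)(C=C)C(C)(C)C(=O)O[Si](C)(C)C)c2)cc(C(C=C)(C=C)C(C)(C)C(=O)O[Si](C)(C)C)c1OC
F12 | step 6 | 3,3'-[ethane-1,2-diylbis(2,3-dimethoxybenzene-5,1-diyl)]bis(3-ethenyl-2,2-dimethylpent-4-enoic acid) | COc1cc(CCc2cc(OC)c(OC)c(C(C=C)(C=C)C(C)(C)C(=O)O)c2)cc(C(C=C)(C=C)C(C)(C)C(=O)O)c1OC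
F13 | step 6 | 3,3'-[ethane-1,2-diylbis(2,3-dimethoxybenzene-5,1-diyl)]bis(3-ethenyl-2,2-dimethylpent-4-en-1-ol) | COc1cc(CCc2cc(OC)c(OC)c(C(C=C)(C=C)C(C)(C)CO)c2)cc(C(C=C)(C=C)C(C)(C)CO)c1OC
F14 | step 9 | tetrakis(1,3-dithiolane) of 15 (dithiolane at each ketone and each aldehyde carbon) | COc1cc(CCc2cc(OC)c(OC)c([C@@]3(C4SCCS4)CCC5(SCCS5)C3(C)C)c2)cc([C@@]2(C3SCCS3)CCC4(SCCS4)C2(C)C)c1OC
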